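**Retrosynthetic overview**

1. Feature: ring B (C1'–C6', bonded through C1' to C3 of the chroman) is a resorcinol with its prenyl group on C3', between the C2' and C4' oxygens. That carbon corresponds to C2 of a cyclohexane-1,3-dione, where an alkyl group sits between the two oxygens by construction.
2. Kanzonol X ⇐ MOM removal and dehydrogenation of a 4-(chroman-3-yl)-2-prenylcyclohexane-1,3-dione ⇐ Michael–Claisen annulation (C1'–C6', then C2'–C3') of (3R)-chroman-3-ylacetate 17 with 7-methylocta-1,6-dien-3-one 22.
3. Ester 17 ⇐ Mitsunobu closure of ring C (O1–C2) ⇐ (R)-β-arylmethyl-γ-butyrolactone ⇐ Rh/Et-DuPhos hydrogenation of the Stobbe half-ester of 2,4-bis(MOM-oxy)-3-prenylbenzaldehyde ⇐ resorcinol by two directed lithiations. Enone 22 ⇐ homoprenyl Grignard reagent + acrolein.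
4. Ring order: ring A is bought as resorcinol, ring C is closed in step 8, ring B is built in step 12 and aromatized in step 14. The only stereocenter, C3, is set in step 5.

Key step: step 12

Remark: the (S,S)-Et-DuPhos rhodium catalyst is assumed to give the (R)-half-ester 10, the sense expected for itaconate-type substrates; if this substrate responded in the opposite sense, the (R,R) ligand would be used.

Abbreviations: prenyl = 3-methylbut-2-en-1-yl; MOM = methoxymethyl; chroman = 3,4-dihydro-2H-1-benzopyran; primed locants refer to ring B.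

**Route**

Step 1
Reactants: 1 resorcinol
Product: 2 1,3-bis(methoxymethoxy)benzene
Conditions: MOMCl (2.5 equiv), i-Pr2NEt (3 equiv), CH2Cl2, 0 °C → rt
Reagents that add atoms: chloromethyl methyl ether, COCCl
Why: O-alkylation of both phenols (Williamson-type acetal formation) installs the two MOM groups that direct the lithiations that follow.

Step 2
Reactants: 2 1,3-bis(methoxymethoxy)benzene; 3 prenyl bromide
Product: 5 1,3-bis(methoxymethoxy)-2-prenylbenzene, via aryllithium 4 (not isolated)
Conditions: n-BuLi (1.1 equiv), THF, 0 °C → rt; CuI (10 mol %), then 3, –78 °C → rt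
Reagents that add atoms: none
Why: Directed ortho-metalation, in which the two MOM ethers cooperatively steer n-BuLi to C2 between them, followed by copper-catalysed SN2 allylation of the aryllithium with the primary bromide, should place the linear prenyl group on the carbon flanked by both oxygens.

Step 3
Reactants: 5 1,3-bis(methoxymethoxy)-2-prenylbenzene
Product: 7 2,4-bis(methoxymethoxy)-3-prenylbenzaldehyde, via aryllithium 6 (not isolated)
Conditions: n-BuLi (1.2 equiv), TMEDA, THF, –20 → 0 °C; DMF, 0 °C → rt; then H2O
Reagents that add atoms: N,N-dimethylformamide, CN(C)C=O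
Why: A second directed ortho-metalation can only take place at C4 (= C6) beside a MOM ether, and formylation of the aryllithium with DMF puts the aldehyde ortho to the oxygen that becomes O1 and para to the one that becomes the C7 oxygen.

Step 4
Reactants: 7 2,4-bis(methoxymethoxy)-3-prenylbenzaldehyde; 8 dimethyl succinate
Product: 9 (3E)-4-[2,4-bis(methoxymethoxy)-3-prenylphenyl]-3-(methoxycarbonyl)but-3-enoic acid
Conditions: NaOMe (2.2 equiv), MeOH, reflux; then 1 M HCl to pH 3, 0 °C
Reagents that add atoms: none
Why: Stobbe condensation, in which the succinate enolate adds to the aldehyde, the aldolate lactonizes onto the distal ester and base-induced ring opening gives the alkylidene succinic half-ester with the free acid on the CH2 arm, the E isomer being expected to predominate.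

Step 5
Reactants: 9 (3E)-4-[2,4-bis(methoxymethoxy)-3-prenylphenyl]-3-(methoxycarbonyl)but-3-enoic acid
Product: 10 (3R)-4-[2,4-bis(methoxymethoxy)-3-prenylphenyl]-3-(methoxycarbonyl)butanoic acid
Conditions: [Rh(cod)((S,S)-Et-DuPhos)]BF4 (0.5 mol %), NaOMe (10 mol %), MeOH, H2 (5 bar), rt
Reagents that add atoms: none
Why: Carboxylate-directed asymmetric hydrogenation of a β-aryl itaconate half-ester by a cationic rhodium–bisphospholane catalyst, a substrate class reduced with high enantioselectivity whatever the alkene geometry, should set C3 through the alkene–carboxylate chelate on the chiral metal centre (R expected with the S,S ligand) and leave the non-coordinating prenyl alkene untouched.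

Step 6
Reactants: 10 (3R)-4-[2,4-bis(methoxymethoxy)-3-prenylphenyl]-3-(methoxycarbonyl)butanoic acid
Product: 13 (4R)-4-[(2,4-dihydroxy-3-prenylphenyl)methyl]oxolan-2-one, via hydroxy acid 11 (not isolated), via bis-MOM lactone 12 (not isolated)
Conditions: LiOMe (1.0 equiv), MeOH, evaporate; LiBH4 (2.5 equiv), THF, 0 °C → rt; MeOH quench, 0 °C; then 3 M HCl, MeOH, rt → 40 °C
Reagents that add atoms: none
Why: LiBH4 reduces the methyl ester but not the lithium carboxylate, acid closes the γ-hydroxy acid to the γ-butyrolactone and methanolic HCl removes both MOM acetals (chemoselective ester reduction, lactonization, acetal cleavage), while the stereocenter, no longer α to a carbonyl, is not at risk.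

Step 7
Reactants: 13 (4R)-4-[(2,4-dihydroxy-3-prenylphenyl)methyl]oxolan-2-one
Product: 15 methyl (3R)-4-(2,4-dihydroxy-3-prenylphenyl)-3-(hydroxymethyl)butanoate, via hydroxy acid 14 (not isolated)
Conditions: LiOH (4 equiv), THF/H2O, argon, 0 °C → rt; 1 M HCl to pH 4–5, 0 °C, EtOAc extraction; TMSCHN2 (1.1 equiv), PhMe/MeOH, 0 °C
Reagents that add atoms: lithium hydroxide, [Li+].[OH-]; trimethylsilyldiazomethane, C[Si](C)(C)C=[N+]=[N-]
Why: Saponification of the lactone, cold acidification to the γ-hydroxy acid (which relactonizes only slowly near pH 4–5) and immediate O-methylation of the carboxylic acid by TMSCHN2, which leaves the less acidic phenols alone, should give the open hydroxy ester needed for ether formation.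

Step 8
Reactants: 15 methyl (3R)-4-(2,4-dihydroxy-3-prenylphenyl)-3-(hydroxymethyl)butanoate
Product: 16 methyl 2-[(3R)-7-hydroxy-8-prenylchroman-3-yl]acetate
Conditions: PPh3 (1.5 equiv), DIAD (1.5 equiv), THF (0.02 M), 0 °C → rt
Reagents that add atoms: none
Why: Intramolecular Mitsunobu etherification, in which the primary alcohol is activated as its alkoxyphosphonium ion and displaced by the ortho phenoxide in a 6-exo-tet closure of ring C, should be favoured because the para hydroxyl cannot reach that carbon and dilution suppresses intermolecular etherification; the stereocenter is not involved.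

Step 9
Reactants: 16 methyl 2-[(3R)-7-hydroxy-8-prenylchroman-3-yl]acetate
Product: 17 methyl 2-[(3R)-7-(methoxymethoxy)-8-prenylchroman-3-yl]acetate
Conditions: MOMCl (1.5 equiv), i-Pr2NEt (2 equiv), CH2Cl2, 0 °C → rt
Reagents that add atoms: chloromethyl methyl ether, COCCl
Why: MOM ether formation on the only phenol protects O7 against the bases of the annulation.

Step 10
Reactants: 18 5-bromo-2-methylpent-2-ene; 19 acrolein
Product: 21 7-methylocta-1,6-dien-3-ol (racemic), via Grignard reagent 20 (not isolated)
Conditions: Mg, THF, rt → 40 °C; then 19, –78 → 0 °C; then H2O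
Reagents that add atoms: none
Why: Grignard formation and 1,2-addition of the homoprenyl Grignard reagent to acrolein give the allylic alcohol, whose carbinol centre is oxidized in the next step.

Step 11
Reactants: 21 7-methylocta-1,6-dien-3-ol
Product: 22 7-methylocta-1,6-dien-3-one
Conditions: Dess–Martin periodinane (1.2 equiv), CH2Cl2, 0 °C → rt; used at once
Reagents that add atoms: none
Why: Dess–Martin oxidation converts the secondary allylic alcohol into the vinyl ketone under neutral, non-aqueous conditions that touch neither alkene.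

Step 12
Reactants: 17 methyl 2-[(3R)-7-(methoxymethoxy)-8-prenylchroman-3-yl]acetate; 22 7-methylocta-1,6-dien-3-one
Product: 25 4-[(3R)-7-(methoxymethoxy)-8-prenylchroman-3-yl]-2-prenylcyclohexane-1,3-dione (mixture at the dione ring carbons), via lithium enolate 23 (not isolated), via keto ester 24 (not isolated)
Conditions: LiN(i-Pr)2 (1.05 equiv), THF, –78 °C; 22 (1.1 equiv, slow addition), –78 → –20 °C; then KOtBu (1.5 equiv), t-BuOH/THF, –20 °C → rt; cold 1 M HCl to pH 4
Reagents that add atoms: none
Why: The lithium enolate 23 adds through its α-carbon to the unsubstituted terminus of vinyl ketone 22 (bond C1'–C6') and gives keto ester 24 as its enolate; this is the Michael half of a Michael–Claisen annulation, the known route from ester enolates and vinyl ketones to 4-substituted cyclohexane-1,3-diones. Under KOtBu/t-BuOH the ketone enolates equilibrate and the prenyl-bearing α-carbon attacks the ester carbonyl in a 6-(enolexo)-exo-trig Claisen (Dieckmann-type) closure that forms C2'–C3' and ring B; the other ketone enolate could only close a four-membered ring, and an enol lactone formed by O-acylation would reopen and drain to the same dione. Loss of methoxide and deprotonation of the 2-alkyl-1,3-dione to its delocalized enolate make the sequence irreversible and should pull any 1,2-adduct back through retro-aldol. No lasting stereocenter is created, since C1' and C3' both become aromatic carbons, while chroman C3, β to the ester and later β to the C2' carbonyl, carries no acidic hydrogen and should keep its R configuration. The selectivity needed is 1,4- over 1,2-addition and monoaddition over oligomerization of the vinyl ketone, which slow addition of 22 to a slight excess of enolate at –78 °C is meant to secure; the MOM ether, the aryl ether and both prenyl groups are inert to these bases.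

Step 13
Reactants: 25 4-[(3R)-7-(methoxymethoxy)-8-prenylchroman-3-yl]-2-prenylcyclohexane-1,3-dione
Product: 26 (3R)-3-[2,4-bis(trimethylsilyloxy)-3-prenylcyclohexa-2,4-dien-1-yl]-7-(methoxymethoxy)-8-prenylchroman
Conditions: TMSOTf (2.5 equiv), Et3N (4 equiv), Et2O, 0 °C; pentane, filtration, used crude
Reagents that add atoms: trimethylsilyl trifluoromethanesulfonate, C[Si](C)(C)OS(=O)(=O)C(F)(F)F
Why: Exhaustive O-silylation of the 1,3-dione by soft enolization should give the 1,3-bis(silyloxy)cyclohexa-1,3-diene, with enolization toward the unhindered C5' methylene expected to prevail (a regioisomeric diene would lead to the same arene), and the amine-buffered conditions should spare the MOM ether and the alkenes.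

Step 14
Reactants: 26 (3R)-3-[2,4-bis(trimethylsilyloxy)-3-prenylcyclohexa-2,4-dien-1-yl]-7-(methoxymethoxy)-8-prenylchroman
Product: 28 4-[(3R)-7-(methoxymethoxy)-8-prenylchroman-3-yl]-2-prenylbenzene-1,3-diol, via aryl trimethylsilyl ether 27 (not isolated)
Conditions: Pd(OAc)2 (1.05 equiv), MeCN, rt; then K2CO3 (10 mol %), MeOH, 0 °C
Reagents that add atoms: none
Why: Saegusa–Ito oxidation, in which divalent palladium attacks the electron-rich diene terminus C5', β-hydride elimination from C6' gives the 3-silyloxycyclohexa-2,5-dienone and zerovalent palladium, and tautomerization aromatizes ring B, is followed by methanolysis of the remaining silyl ether.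

Step 15
Reactants: 28 4-[(3R)-7-(methoxymethoxy)-8-prenylchroman-3-yl]-2-prenylbenzene-1,3-diol
Product: 29 Kanzonol X
Conditions: 3 M HCl (aq), MeOH, rt (→ 40 °C if needed), monitored
Reagents that add atoms: none
Why: Acid-catalysed acetal cleavage of the aryl MOM ether under mild methanolic conditions of the kind used on ortho-prenyl phenols should give the target with C3 untouched.

**Compound list**

1 | resorcinol | Oc1cccc(O)c1 | starting material
2 | 1,3-bis(methoxymethoxy)benzene | COCOc1cccc(OCOC)c1 | intermediate
3 | prenyl bromide (1-bromo-3-methylbut-2-ene) | CC(C)=CCBr | starting material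
4 | 2-lithio-1,3-bis(methoxymethoxy)benzene | COCOc1cccc(OCOC)c1[Li] | intermediate
5 | 1,3-bis(methoxymethoxy)-2-prenylbenzene | COCOc1cccc(OCOC)c1CC=C(C)C | intermediate
6 | 4-lithio-1,3-bis(methoxymethoxy)-2-prenylbenzene | [Li]c1ccc(OCOC)c(CC=C(C)C)c1OCOC | intermediate
7 | 2,4-bis(methoxymethoxy)-3-prenylbenzaldehyde | O=Cc1ccc(OCOC)c(CC=C(C)C)c1OCOC | intermediate
8 | dimethyl succinate | COC(=O)CCC(=O)OC | starting material
9 | (3E)-4-[2,4-bis(methoxymethoxy)-3-prenylphenyl]-3-(methoxycarbonyl)but-3-enoic acid | COC(=O)/C(CC(=O)O)=C/c1ccc(OCOC)c(CC=C(C)C)c1OCOC | intermediate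
10 | (3R)-4-[2,4-bis(methoxymethoxy)-3-prenylphenyl]-3-(methoxycarbonyl)butanoic acid | OC(=O)C[C@H](C(=O)OC)Cc1ccc(OCOC)c(CC=C(C)C)c1OCOC | intermediate
11 | (3R)-4-[2,4-bis(methoxymethoxy)-3-prenylphenyl]-3-(hydroxymethyl)butanoic acid | OC(=O)C[C@H](CO)Cc1ccc(OCOC)c(CC=C(C)C)c1OCOC | intermediate
12 | (4R)-4-{[2,4-bis(methoxymethoxy)-3-prenylphenyl]methyl}oxolan-2-one | O=C1C[C@@H](Cc2ccc(OCOC)c(CC=C(C)C)c2OCOC)CO1 | intermediate
13 | (4R)-4-[(2,4-dihydroxy-3-prenylphenyl)methyl]oxolan-2-one | O=C1C[C@@H](Cc2ccc(O)c(CC=C(C)C)c2O)CO1 | intermediate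
14 | (3R)-4-(2,4-dihydroxy-3-prenylphenyl)-3-(hydroxymethyl)butanoic acid | OC(=O)C[C@H](CO)Cc1ccc(O)c(CC=C(C)C)c1O | intermediate
15 | methyl (3R)-4-(2,4-dihydroxy-3-prenylphenyl)-3-(hydroxymethyl)butanoate | COC(=O)C[C@H](CO)Cc1ccc(O)c(CC=C(C)C)c1O | intermediate
16 | methyl 2-[(3R)-7-hydroxy-8-prenylchroman-3-yl]acetate | COC(=O)C[C@@H]1COc2c(CC=C(C)C)c(O)ccc2C1 | intermediate
17 | methyl 2-[(3R)-7-(methoxymethoxy)-8-prenylchroman-3-yl]acetate | COC(=O)C[C@@H]1COc2c(CC=C(C)C)c(OCOC)ccc2C1 | intermediate
18 | 5-bromo-2-methylpent-2-ene | CC(C)=CCCBr | starting material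
19 | acrolein | C=CC=O | starting material
20 | (4-methylpent-3-en-1-yl)magnesium bromide | CC(C)=CCC[Mg]Br | intermediate
21 | 7-methylocta-1,6-dien-3-ol (racemic) | C=CC(O)CCC=C(C)C | intermediate
22 | 7-methylocta-1,6-dien-3-one | C=CC(=O)CCC=C(C)C | intermediate
23 | lithium enolate of ester 17 | COC(O[Li])=C[C@@H]1COc2c(CC=C(C)C)c(OCOC)ccc2C1 | intermediate
24 | methyl 2-[(3R)-7-(methoxymethoxy)-8-prenylchroman-3-yl]-9-methyl-5-oxodec-8-enoate (mixture at C2) | COC(=O)C(CCC(=O)CCC=C(C)C)[C@@H]1COc2c(CC=C(C)C)c(OCOC)ccc2C1 | intermediate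
25 | 4-[(3R)-7-(methoxymethoxy)-8-prenylchroman-3-yl]-2-prenylcyclohexane-1,3-dione (mixture at the dione ring carbons) | O=C1CCC([C@@H]2COc3c(CC=C(C)C)c(OCOC)ccc3C2)C(=O)C1CC=C(C)C | intermediate
26 | (3R)-3-[2,4-bis(trimethylsilyloxy)-3-prenylcyclohexa-2,4-dien-1-yl]-7-(methoxymethoxy)-8-prenylchroman (mixture at C1') | C[Si](C)(C)OC1=CCC([C@@H]2COc3c(CC=C(C)C)c(OCOC)ccc3C2)C(O[Si](C)(C)C)=C1CC=C(C)C | intermediate
27 | (3R)-3-[4-hydroxy-3-prenyl-2-(trimethylsilyloxy)phenyl]-7-(methoxymethoxy)-8-prenylchroman | CC(C)=CCc1c(O)ccc([C@@H]2COc3c(CC=C(C)C)c(OCOC)ccc3C2)c1O[Si](C)(C)C | intermediate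
28 | 4-[(3R)-7-(methoxymethoxy)-8-prenylchroman-3-yl]-2-prenylbenzene-1,3-diol | CC(C)=CCc1c(O)ccc([C@@H]2COc3c(CC=C(C)C)c(OCOC)ccc3C2)c1O | intermediate
29 | Kanzonol X, 4-[(3R)-7-hydroxy-8-prenylchroman-3-yl]-2-prenylbenzene-1,3-diol | CC(C)=CCc1c(O)ccc([C@@H]2COc3c(ccc(O)c3CC=C(C)C)C2)c1O | target

**Step count**

Total: 15 steps. Longest linear sequence: 13 steps (steps 1–9 and 12–15); steps 10–11 form the two-step side branch to enone 22.

**Steps most likely to fail**

Step 12 (key step). The enolate may add 1,2 to the vinyl ketone, the vinyl ketone may oligomerize anionically faster than it is captured, or proton transfer to the cyclizing enolate may stall. Fallback from 17: LiN(i-Pr)2 and TMSCl in THF at –78 °C give the methyl trimethylsilyl ketene acetal F1. Fluoride-catalysed Mukaiyama–Michael addition of F1 to 22 (catalytic tris(dimethylamino)sulfonium difluorotrimethylsilicate, THF, –78 °C), in which no free basic enolate meets the vinyl ketone, gives the silyl enol ether adduct F2. Mild aqueous hydrolysis gives keto ester 24, now isolated, and KOtBu in THF closes it by Claisen condensation to dione 25, where the route is rejoined.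

Step 14. Palladation of the crowded diene may be slow, adventitious desilylation may return the dione, or divalent palladium may attack a prenyl alkene or cyclize the freed phenol onto it oxidatively. Fallback from 25: dianion formation (LiN(i-Pr)2, 2.2 equiv, THF/DMPU, –78 → 0 °C) and selenenylation with PhSeCl at the unsubstituted α'-carbon C5' give the 6-(phenylselanyl) dione F3. Oxidation with mCPBA (1 equiv, CH2Cl2, –78 °C) gives selenoxide F4. Its syn-elimination on warming with Et3N introduces the C5'=C6' alkene, and the cyclohexenedione tautomerizes to resorcinol 28, where the route is rejoined.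

Step 7. The γ-hydroxy acid or its methyl ester may close back to the lactone before ring C is formed, or a phenol may be methylated. Fallback from 13: heating with Cs2CO3 in DMF (about 110 °C) lets the ortho phenoxide attack the lactone CH2–O carbon in a 6-exo-tet alkyl–oxygen cleavage, the reaction type by which phenoxides open γ-butyrolactone to 4-aryloxybutanoic acids. This gives 2-[(3R)-7-hydroxy-8-prenylchroman-3-yl]acetic acid F5 directly. TMSCHN2 in PhMe/MeOH then gives ester 16, where the route is rejoined; steps 7 and 8 are replaced.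

**Further compounds**

F1 | step 12 | (3R)-3-[2-methoxy-2-(trimethylsilyloxy)ethenyl]-7-(methoxymethoxy)-8-prenylchroman (silyl ketene acetal of 17) | COC(O[Si](C)(C)C)=C[C@@H]1COc2c(CC=C(C)C)c(OCOC)ccc2C1
F2 | step 12 | methyl 2-[(3R)-7-(methoxymethoxy)-8-prenylchroman-3-yl]-9-methyl-5-(trimethylsilyloxy)deca-4,8-dienoate | COC(=O)C(CC=C(O[Si](C)(C)C)CCC=C(C)C)[C@@H]1COc2c(CC=C(C)C)c(OCOC)ccc2C1
F3 | step 14 | 4-[(3R)-7-(methoxymethoxy)-8-prenylchroman-3-yl]-6-(phenylselanyl)-2-prenylcyclohexane-1,3-dione | O=C1C([Se]c2ccccc2)CC([C@@H]3COc4c(CC=C(C)C)c(OCOC)ccc4C3)C(=O)C1CC=C(C)C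
F4 | step 14 | 4-[(3R)-7-(methoxymethoxy)-8-prenylchroman-3-yl]-6-(phenylseleninyl)-2-prenylcyclohexane-1,3-dione | O=C1C([Se](=O)c2ccccc2)CC([C@@H]3COc4c(CC=C(C)C)c(OCOC)ccc4C3)C(=O)C1CC=C(C)C
F5 | step 7 | 2-[(3R)-7-hydroxy-8-prenylchroman-3-yl]acetic acid | OC(=O)C[C@@H]1COc2c(CC=C(C)C)c(O)ccc2C1
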